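**Plan**

1. Retrosynthesis: the butenolide is cut at C12–C13 (B-alkyl Suzuki coupling) and C8=C17 at the C8 ketone; the C2/C3 hydroxyls and C18 are traced back to a C3 silyl enol ether. Then C1–C2 and C5–C10 are cut together (intramolecular Diels–Alder), and last C6–C7, C9–C11 and C10–C1 around a butyrolactone.
2. Enabling feature: in ring A the C3 oxygen sits next to C4, so ring A is the adduct of a 2-silyloxydiene C2=C3–C4=C5. C10 carries a one-carbon group (C20) that is 1,3 to the sp2 carbon C8 on ring B, so C20 and C8 can be tied as a γ-lactone C20(=O)–O–C8, which turns C10=C1 into an α-methylene lactone dienophile.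
3. Forward: a lactone from L-glutamic acid supplies C7–C8–C9–C10–C20. Chain extension (C6, C5), butenolide formation, vinyl conjugate addition/Mannich reaction (C11–C12, C1), enone formation (C4–C2) and silylation give the triene; one cycloaddition then closes rings A and B. Ring A is oxygenated, the lactone is dismantled (C20 to methyl, C8 to methylene) and the butenolide is coupled on.
4. Stereochemistry: C8 comes from the chiral pool and is erased later. C9 is set by anti conjugate addition, C10 and C5 in the cycloaddition (lactone face, endo rule), and C4, C2 and C3 by attack anti to the axial C20/C19 groups.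

Key step: step 8

Remark: labdane numbering is used throughout (C1–C10 decalin, C11–C16 side chain and butenolide, C17 exocyclic methylene carbon, C18 hydroxymethyl and C19 methyl on C4, C20 the one-carbon group on C10). "C20 face" is the decalin face that carries C20; "H5 face" is the opposite one.
Assumption: tosylate 1 (made from L-glutamic acid), Grignard reagent 2, ylide 12 and bromobutenolide 27 are taken as purchasable.

**Route**

Step 1
Reactants: 1 (S)-(5-oxooxolan-2-yl)methyl 4-methylbenzenesulfonate; 2 (1,3-dioxolan-2-ylmethyl)magnesium bromide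
Product: 3 (R)-5-[2-(1,3-dioxolan-2-yl)ethyl]oxolan-2-one
Conditions: 2 (1.5 equiv, slow addition), Li2CuCl4 (5 mol %), THF, −78 → −15 °C
Reagents that add atoms: none
Why: Copper-catalysed cross-coupling of a Grignard reagent with a primary tosylate displaces only the exocyclic sulfonate at low temperature, so the lactone carbonyl and the C8 stereocentre are untouched (the descriptor changes from S to R only through the priority change).

Step 2
Reactants: 3 (R)-5-[2-(1,3-dioxolan-2-yl)ethyl]oxolan-2-one
Product: 5 (R)-5-[2-(1,3-dioxolan-2-yl)ethyl]furan-2(5H)-one, via α-phenylselanyl lactone 4 (not isolated)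
Conditions: lithium diisopropylamide, THF, −78 °C; PhSeBr; then 30% H2O2, pyridine, CH2Cl2, 0 °C → rt
Reagents that add atoms: none
Why: α-Selenenylation of the lactone enolate followed by selenoxide syn-elimination can place the new double bond only in the ring between C10 and C9 and does not touch C8.

Step 3
Reactants: 5 (R)-5-[2-(1,3-dioxolan-2-yl)ethyl]furan-2(5H)-one; 6 vinylmagnesium bromide
Product: 8 (3R,4S,5R)-3-[(dimethylamino)methyl]-5-[2-(1,3-dioxolan-2-yl)ethyl]-4-ethenyloxolan-2-one, via bromomagnesium lactone enolate 7 (not isolated)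
Conditions: 6 (1.5 equiv), CuBr·SMe2 (10 mol %), THF, −78 → −40 °C; then Me2N=CH2+ I− (2 equiv), −78 → 0 °C
Reagents that add atoms: N,N-dimethylmethyleneiminium iodide, C=[N+](C)C.[I-]
Why: Copper-catalysed conjugate addition of the vinyl Grignard reagent should occur on the butenolide face anti to the C8 side chain (4,5-trans, sets C9), and the magnesium enolate is trapped in a Mannich reaction anti to the new vinyl group, a three-component conjugate addition–Mannich coupling.

Step 4
Reactants: 8 (3R,4S,5R)-3-[(dimethylamino)methyl]-5-[2-(1,3-dioxolan-2-yl)ethyl]-4-ethenyloxolan-2-one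
Product: 10 (4S,5R)-5-[2-(1,3-dioxolan-2-yl)ethyl]-4-ethenyl-3-methylideneoxolan-2-one, via trimethylammonium iodide 9 (not isolated)
Conditions: MeI, MeOH, rt; then NaHCO3 (aq.), CH2Cl2, rt
Reagents that add atoms: none
Why: Exhaustive N-methylation and E1cB loss of trimethylamine (Mannich-base route to α-methylene lactones) under bicarbonate should be mild enough that the exocyclic alkene does not migrate into the ring and C9 is not epimerised.

Step 5
Reactants: 10 (4S,5R)-5-[2-(1,3-dioxolan-2-yl)ethyl]-4-ethenyl-3-methylideneoxolan-2-one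
Product: 11 3-[(2R,3S)-3-ethenyl-4-methylidene-5-oxooxolan-2-yl]propanal
Conditions: 1 M HCl, THF, rt
Reagents that add atoms: water, O
Why: Acid-catalysed acetal hydrolysis frees the C5 aldehyde while the α-methylene lactone and the vinyl group are stable to dilute aqueous acid at room temperature.

Step 6
Reactants: 11 3-[(2R,3S)-3-ethenyl-4-methylidene-5-oxooxolan-2-yl]propanal; 12 3-(triphenylphosphoranylidene)butan-2-one
Product: 13 (4S,5R)-4-ethenyl-3-methylidene-5-[(3E)-4-methyl-5-oxohex-3-en-1-yl]oxolan-2-one
Conditions: 12 (1.3 equiv), toluene, 80 °C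
Reagents that add atoms: none
Why: Wittig olefination with an α-branched acyl-stabilised ylide should give the (E)-trisubstituted enone (C6 trans to the acetyl group), and the neutral ylide is too weak a nucleophile to add to the α-methylene lactone.

Step 7
Reactants: 13 (4S,5R)-4-ethenyl-3-methylidene-5-[(3E)-4-methyl-5-oxohex-3-en-1-yl]oxolan-2-one
Product: 14 (4S,5R)-4-ethenyl-3-methylidene-5-[(3E)-4-methyl-5-(trimethylsilyloxy)hexa-3,5-dien-1-yl]oxolan-2-one
Conditions: LiN(SiMe3)2 (1.1 equiv), Me3SiCl (in situ quench), THF, −78 °C; cold NaHCO3 work-up, used crude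
Reagents that add atoms: chlorotrimethylsilane, C[Si](C)(C)Cl
Why: Kinetic deprotonation of the methyl ketone at C2 by the hindered amide with in situ O-silylation gives the cross-conjugated 2-silyloxydiene before the enolate can add to the α-methylene lactone, and leaves the (E)-C4=C5 bond and C9 untouched.

Step 8
Reactants: 14 (4S,5R)-4-ethenyl-3-methylidene-5-[(3E)-4-methyl-5-(trimethylsilyloxy)hexa-3,5-dien-1-yl]oxolan-2-one
Product: 15 tricyclic trimethylsilyl enol ether lactone (Δ3-3-silyloxy trans-decalin bridged by the C20(=O)–O–C8 lactone)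
Conditions: toluene (0.01 M), BHT (cat.), 110 °C
Reagents that add atoms: none
Why: The 2-silyloxydiene (HOMO raised by the C3 oxygen, largest coefficient at C2) and the α-methylene-γ-butyrolactone (LUMO lowered by the C20 carbonyl, largest coefficient at C1) should combine in a concerted, asynchronous, polarity-matched intramolecular Diels–Alder reaction of type 1 that forms C1–C2 and C5–C10 together. The closest known reaction types are the thermal Diels–Alder addition of 2-silyloxydienes to α-methylene lactones and the intramolecular Diels–Alder reaction of 1,3,9-decatrienes whose dienophile carries the activating carbonyl on its inner carbon. Ring A (C1–C2–C3–C4–C5–C10) closes as the cyclohexene of the [4+2] union itself, and ring B (C5–C6–C7–C8–C9–C10) closes at the same moment as a chair six-membered ring fused to ring A through the tether C6–C7–C8–C9 and bridged by the lactone (a 6-oxabicyclo[3.2.1]octan-7-one unit). C10 is controlled by the C8 stereocentre, because the short C6–C7 link lets the diene reach the exocyclic alkene only on the lactone face that carries C7, which puts C20 and O8 cis-diaxial on ring B and C20 cis to the C9 vinyl group as in the target; C5 is controlled by the endo orientation of the C20 carbonyl below C3 of the diene together with the (E)-C4=C5 geometry, which places H5 anti to C20 (trans-decalin). The step needs endo over exo selectivity (trans- over cis-fusion) and intra- over intermolecular reaction: the first is secured by secondary overlap of the lactone carbonyl with the diene and by the chair of the forming ring B with C4 equatorial, the second by high dilution, while the C9 vinyl group is an unactivated bystander.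

Step 9
Reactants: 15 tricyclic trimethylsilyl enol ether lactone
Product: 16 C4-hydroxymethyl C3-ketone lactone
Conditions: aq. HCHO (37%), Yb(OTf)3 (10 mol %), THF, rt
Reagents that add atoms: formaldehyde, C=O
Why: A lanthanide-triflate-catalysed aqueous Mukaiyama aldol reaction with formaldehyde uses the enol ether regiochemistry delivered by the cycloaddition, and formaldehyde should approach C4 from the H5 face because the C20 face is blocked by the syn-axial lactone carbon on C10, which makes the CH2OH group equatorial and the C19 methyl axial.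

Step 10
Reactants: 16 C4-hydroxymethyl C3-ketone lactone
Product: 19 2-hydroxy-3-ketone lactone, via bis(trimethylsilyl) enol ether 17 (not isolated), via 2-silyloxy ketone 18 (not isolated)
Conditions: Me3SiOTf, Et3N, CH2Cl2, 0 °C; then mCPBA, NaHCO3, CH2Cl2, −20 °C; then 1 M HCl, THF, 0 °C
Reagents that add atoms: 3-chloroperbenzoic acid, OOC(=O)c1cccc(Cl)c1
Why: In this Rubottom oxidation the ketone can enolise only towards C2, and the peracid should attack the Δ2 silyl enol ether (much more electron-rich than the vinyl group) from the H5 face, away from the axial C19 methyl and C20, to give the equatorial 2-hydroxy ketone, which is also the thermodynamically preferred epimer.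

Step 11
Reactants: 19 2-hydroxy-3-ketone lactone
Product: 20 2,3,18-triol lactone
Conditions: NaBH4, MeOH, −20 → 0 °C
Reagents that add atoms: none
Why: Borohydride reduction of a cyclohexanone flanked by a quaternary centre should proceed by axial hydride attack from the H5 face (the C20 face is shielded by the axial C19 methyl), giving the equatorial 3-OH trans to the 2-OH, while the hindered non-enolisable lactone is not reduced at 0 °C.

Step 12
Reactants: 20 2,3,18-triol lactone
Product: 21 tris(tert-butyldimethylsilyl) ether lactone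
Conditions: tBuMe2SiOTf (4.5 equiv), 2,6-lutidine, CH2Cl2, 0 °C → rt
Reagents that add atoms: tert-butyldimethylsilyl trifluoromethanesulfonate, CC(C)(C)[Si](C)(C)OS(=O)(=O)C(F)(F)F
Why: A silyl triflate with a hindered pyridine base silylates primary and hindered secondary hydroxyl groups alike, so the triol is masked in one operation before the hydride and oxidation steps.

Step 13
Reactants: 21 tris(tert-butyldimethylsilyl) ether lactone
Product: 22 bridged lactol (C20 hemiacetal)
Conditions: diisobutylaluminium hydride (1.3 equiv), CH2Cl2, −78 °C; aq. potassium sodium tartrate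
Reagents that add atoms: none
Why: Half-reduction of a lactone with diisobutylaluminium hydride at −78 °C stops at the stable tetrahedral aluminate, which gives the lactol on work-up.

Step 14
Reactants: 22 bridged lactol (C20 hemiacetal)
Product: 24 C8 alcohol carrying the C10 methyl group, via tosylhydrazone 23 (not isolated)
Conditions: TsNHNH2, EtOH, 60 °C; then catecholborane, CHCl3, 0 °C → rt; then NaOAc·3H2O, 60 °C
Reagents that add atoms: none
Why: The lactol should react through its open hydroxy-aldehyde form to give the tosylhydrazone, and hydride transfer from catecholborane followed by acetate-induced loss of sulfinate and nitrogen (Caglioti reduction) turns the neopentyl C20 aldehyde into the C10 methyl group under conditions that spare silyl ethers and the vinyl group.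

Step 15
Reactants: 24 C8 alcohol carrying the C10 methyl group
Product: 25 C8 ketone
Conditions: Dess–Martin periodinane, NaHCO3, CH2Cl2, 0 °C → rt
Reagents that add atoms: none
Why: Dess–Martin oxidation of the only free hydroxyl (axial, C8) gives the ketone under buffered, non-enolising conditions, so C9 keeps its configuration, the vinyl group does not move into conjugation, and the C8 stereocentre, having done its work, is erased.

Step 16
Reactants: 25 C8 ketone
Product: 26 C8(17)-methylene compound with the C9 vinyl group
Conditions: Zn, CH2Br2, TiCl4, THF/CH2Cl2, 0 °C → rt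
Reagents that add atoms: dibromomethane, BrCBr
Why: Lombardo–Takai methylenation is non-basic and so should convert the hindered, enolisable β,γ-unsaturated ketone into the exocyclic alkene without epimerising C9 or isomerising the vinyl group.

Step 17
Reactants: 26 C8(17)-methylene compound with the C9 vinyl group; 27 4-bromofuran-2(5H)-one
Product: 29 tris(tert-butyldimethylsilyl) ether of the target, via B-alkyl-9-borabicyclononane 28 (not isolated)
Conditions: 9-BBN-H (1.3 equiv), THF, 0 °C → rt; then 27, Pd(dppf)Cl2 (5 mol %), AsPh3 (10 mol %), K3PO4 (aq.), DMF, 45 °C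
Reagents that add atoms: none
Why: 9-BBN hydroborates the monosubstituted vinyl group much faster than the 1,1-disubstituted ring methylene and places boron on C12, and the B-alkyl Suzuki–Miyaura coupling with the β-bromobutenolide then forms C12–C13 without touching any stereocentre.

Step 18
Reactants: 29 tris(tert-butyldimethylsilyl) ether of the target
Product: 30 4-{2-[(1R,4aS,5S,6S,7S,8aS)-6,7-dihydroxy-5-(hydroxymethyl)-5,8a-dimethyl-2-methylidenedecahydronaphthalen-1-yl]ethyl}furan-2(5H)-one
Conditions: HF·pyridine, pyridine, THF, 0 °C → rt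
Reagents that add atoms: none
Why: Buffered fluoride cleaves the three silyl ethers without acid-catalysed migration of the exocyclic alkene or opening of the butenolide.

**Compound list**

1 | (S)-(5-oxooxolan-2-yl)methyl 4-methylbenzenesulfonate | O=C1CC[C@@H](COS(=O)(=O)c2ccc(C)cc2)O1 | starting material
2 | (1,3-dioxolan-2-ylmethyl)magnesium bromide | Br[Mg]CC1OCCO1 | starting material
3 | (R)-5-[2-(1,3-dioxolan-2-yl)ethyl]oxolan-2-one | O=C1CC[C@@H](CCC2OCCO2)O1 | intermediate
4 | (5R)-5-[2-(1,3-dioxolan-2-yl)ethyl]-3-(phenylselanyl)oxolan-2-one, both C3 epimers | O=C1C([Se]c2ccccc2)C[C@@H](CCC2OCCO2)O1 | intermediate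
5 | (R)-5-[2-(1,3-dioxolan-2-yl)ethyl]furan-2(5H)-one | O=C1C=C[C@@H](CCC2OCCO2)O1 | intermediate
6 | vinylmagnesium bromide | C=C[Mg]Br | starting material
7 | bromomagnesium enolate of (5R)-trans-5-[2-(1,3-dioxolan-2-yl)ethyl]-4-ethenyloxolan-2-one | C=C[C@H]1C=C(O[Mg]Br)O[C@@H]1CCC1OCCO1 | intermediate
8 | (3R,4S,5R)-3-[(dimethylamino)methyl]-5-[2-(1,3-dioxolan-2-yl)ethyl]-4-ethenyloxolan-2-one | CN(C)C[C@H]1[C@H](C=C)[C@@H](CCC2OCCO2)OC1=O | intermediate
9 | N-methyl quaternary ammonium iodide of 8 | C[N+](C)(C)C[C@H]1[C@H](C=C)[C@@H](CCC2OCCO2)OC1=O.[I-] | intermediate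
10 | (4S,5R)-5-[2-(1,3-dioxolan-2-yl)ethyl]-4-ethenyl-3-methylideneoxolan-2-one | C=C1[C@H](C=C)[C@@H](CCC2OCCO2)OC1=O | intermediate
11 | 3-[(2R,3S)-3-ethenyl-4-methylidene-5-oxooxolan-2-yl]propanal | C=C1[C@H](C=C)[C@@H](CCC=O)OC1=O | intermediate
12 | 3-(triphenylphosphoranylidene)butan-2-one | CC(=O)C(C)=P(c1ccccc1)(c1ccccc1)c1ccccc1 | starting material
13 | (4S,5R)-4-ethenyl-3-methylidene-5-[(3E)-4-methyl-5-oxohex-3-en-1-yl]oxolan-2-one | C=C1[C@H](C=C)[C@@H](CC/C=C(\C)C(C)=O)OC1=O | intermediate
14 | (4S,5R)-4-ethenyl-3-methylidene-5-[(3E)-4-methyl-5-(trimethylsilyloxy)hexa-3,5-dien-1-yl]oxolan-2-one | C=C1[C@H](C=C)[C@@H](CC/C=C(\C)C(=C)O[Si](C)(C)C)OC1=O | intermediate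
15 | trans-decalin with C3(OSiMe3)=C4(CH3), γ-lactone C20(=O)–O–C8 bridging ring B on the C20 face, C9 ethenyl equatorial on the C20 face, H5 on the opposite face | O=C1O[C@@H]2CC[C@@H]3C(C)=C(O[Si](C)(C)C)CC[C@]13[C@@H]2C=C | intermediate
16 | as 15 but C3 ketone and quaternary C4 with CH2OH equatorial (H5 face) and CH3 axial (C20 face) | O=C1O[C@@H]2CC[C@@H]3[C@@](C)(CO)C(=O)CC[C@]13[C@@H]2C=C | intermediate
17 | Δ2 trimethylsilyl enol ether of 16 with C18–OSiMe3 | O=C1O[C@@H]2CC[C@@H]3[C@@](C)(CO[Si](C)(C)C)C(O[Si](C)(C)C)=CC[C@]13[C@@H]2C=C | intermediate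
18 | 3-ketone with equatorial 2-OSiMe3 (H5 face) and C18–OSiMe3 | O=C1O[C@@H]2CC[C@@H]3[C@@](C)(CO[Si](C)(C)C)C(=O)[C@@H](O[Si](C)(C)C)C[C@]13[C@@H]2C=C | intermediate
19 | 3-ketone lactone with equatorial 2-OH (H5 face) and C18–OH | O=C1O[C@@H]2CC[C@@H]3[C@@](C)(CO)C(=O)[C@@H](O)C[C@]13[C@@H]2C=C | intermediate
20 | triol lactone: 2-OH equatorial (H5 face), 3-OH equatorial (C20 face), C18–OH | O=C1O[C@@H]2CC[C@@H]3[C@@](C)(CO)[C@H](O)[C@@H](O)C[C@]13[C@@H]2C=C | intermediate
21 | 2,3,18-tris(tert-butyldimethylsilyl) ether of 20 | O=C1O[C@@H]2CC[C@@H]3[C@@](C)(CO[Si](C)(C)C(C)(C)C)[C@H](O[Si](C)(C)C(C)(C)C)[C@@H](O[Si](C)(C)C(C)(C)C)C[C@]13[C@@H]2C=C | intermediate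
22 | lactol of 21 (C20 hemiacetal bridged to O8, both anomers) | OC1O[C@@H]2CC[C@@H]3[C@@](C)(CO[Si](C)(C)C(C)(C)C)[C@H](O[Si](C)(C)C(C)(C)C)[C@@H](O[Si](C)(C)C(C)(C)C)C[C@]13[C@@H]2C=C | intermediate
23 | open-chain C20 (E)-tosylhydrazone with free axial 8-OH | O[C@@H]1CC[C@H]2[C@@](/C=N/NS(=O)(=O)c3ccc(C)cc3)(C[C@H](O[Si](C)(C)C(C)(C)C)[C@@H](O[Si](C)(C)C(C)(C)C)[C@]2(C)CO[Si](C)(C)C(C)(C)C)[C@@H]1C=C | intermediate
24 | trans-decalin with C10 methyl, axial 8-OH (C20 face), C9 ethenyl, ring A tris-silyl ether | O[C@@H]1CC[C@H]2[C@@](C)(C[C@H](O[Si](C)(C)C(C)(C)C)[C@@H](O[Si](C)(C)C(C)(C)C)[C@]2(C)CO[Si](C)(C)C(C)(C)C)[C@@H]1C=C | intermediate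
25 | C8 ketone of 24 | O=C1CC[C@H]2[C@@](C)(C[C@H](O[Si](C)(C)C(C)(C)C)[C@@H](O[Si](C)(C)C(C)(C)C)[C@]2(C)CO[Si](C)(C)C(C)(C)C)[C@@H]1C=C | intermediate
26 | C8(17) exocyclic methylene compound with C9 ethenyl | C=C1CC[C@H]2[C@@](C)(C[C@H](O[Si](C)(C)C(C)(C)C)[C@@H](O[Si](C)(C)C(C)(C)C)[C@]2(C)CO[Si](C)(C)C(C)(C)C)[C@@H]1C=C | intermediate
27 | 4-bromofuran-2(5H)-one | O=C1C=C(Br)CO1 | starting material
28 | B-alkyl-9-borabicyclo[3.3.1]nonane with boron on C12 | C=C1CC[C@H]2[C@@](C)(C[C@H](O[Si](C)(C)C(C)(C)C)[C@@H](O[Si](C)(C)C(C)(C)C)[C@]2(C)CO[Si](C)(C)C(C)(C)C)[C@@H]1CCB1C2CCCC1CCC2 | intermediate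
29 | 2,3,18-tris(tert-butyldimethylsilyl) ether of the target | C=C1CC[C@H]2[C@@](C)(C[C@H](O[Si](C)(C)C(C)(C)C)[C@@H](O[Si](C)(C)C(C)(C)C)[C@]2(C)CO[Si](C)(C)C(C)(C)C)[C@@H]1CCC1=CC(=O)OC1 | intermediate
30 | 4-{2-[(1R,4aS,5S,6S,7S,8aS)-6,7-dihydroxy-5-(hydroxymethyl)-5,8a-dimethyl-2-methylidenedecahydronaphthalen-1-yl]ethyl}furan-2(5H)-one | C=C1CC[C@H]2[C@@](C)(C[C@H](O)[C@@H](O)[C@]2(C)CO)[C@@H]1CCC1=CC(=O)OC1 | target

**Count and risks**

Total steps: 18. Longest linear sequence: 18 steps (1 → 30).

Steps most likely to fail:

Step 8. The endo preference may be too small, so that the exo transition state delivers the cis-fused adduct, or the trimethylsilyl dienol ether may decay (hydrolysis, 1,5-hydrogen shift) before it cyclises at 110 °C. The fallback sets out from 13 and comes back at 16. Enone 13 is silylated with tBuMe2SiOTf/Et3N (CH2Cl2, −78 → 0 °C) to the isolable tert-butyldimethylsilyl dienol ether F1. The thermal pericyclic step is then replaced by a Lewis-acid-driven polar annulation: complexation of the lactone carbonyl with Me2AlCl (CH2Cl2, −78 → −30 °C) lowers the dienophile LUMO, so that the Mukaiyama–Michael-type first bond (C2–C1) and the ring closure (C10–C5) take place at low temperature through the compact endo arrangement. This gives the tert-butyldimethylsilyl enol ether lactone F2, which is hydroxymethylated with aqueous formaldehyde and Sc(OTf)3 to rejoin the route at 16. This fallback is the closest to a change of conditions only; it changes the diene protecting group, the activation mode and the temperature regime, but not the bond construction.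

Step 14. Hydrazone formation from the hindered bridged lactol may be slow because the ring–chain equilibrium lies on the lactol side, or the reduction may stop short and return lactol. The fallback sets out from 22 and comes back at 24. NaBH4 (EtOH, 0 °C → rt) opens the lactol to the 8,20-diol F3. The primary C20 hydroxyl is acylated selectively with phenyl chlorothionoformate (pyridine, DMAP, CH2Cl2, 0 °C) to the C20 O-phenyl thionocarbonate F4, and Barton–McCombie deoxygenation (Bu3SnH, AIBN, toluene, 110 °C) gives 24.

Step 9. Protodesilylation of the hindered tetrasubstituted enol ether in the aqueous medium may outrun C–C bond formation, or formaldehyde may be lost again by retro-aldol cleavage. The fallback sets out from 15 and comes back at 16. Anhydrous SN1-type alkylation of the silyl enol ether with benzyl chloromethyl ether and TiCl4 (CH2Cl2, −78 °C), with the same facial preference, gives the C18 benzyl ether F5. BCl3 (CH2Cl2, −78 °C) removes the benzyl group to give 16.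

Further compounds
F1 | step 8 | (4S,5R)-5-[(3E)-5-(tert-butyldimethylsilyloxy)-4-methylhexa-3,5-dien-1-yl]-4-ethenyl-3-methylideneoxolan-2-one | C=C1[C@H](C=C)[C@@H](CC/C=C(\C)C(=C)O[Si](C)(C)C(C)(C)C)OC1=O
F2 | step 8 | tert-butyldimethylsilyl enol ether analogue of 15 | O=C1O[C@@H]2CC[C@@H]3C(C)=C(O[Si](C)(C)C(C)(C)C)CC[C@]13[C@@H]2C=C
F3 | step 14 | 8,20-diol (C10 hydroxymethyl, axial 8-OH, ring A tris-silyl ether, C9 ethenyl) | O[C@@H]1CC[C@H]2[C@@](CO)(C[C@H](O[Si](C)(C)C(C)(C)C)[C@@H](O[Si](C)(C)C(C)(C)C)[C@]2(C)CO[Si](C)(C)C(C)(C)C)[C@@H]1C=C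
F4 | step 14 | C20 O-phenyl thionocarbonate of F3 | O[C@@H]1CC[C@H]2[C@@](COC(=S)Oc3ccccc3)(C[C@H](O[Si](C)(C)C(C)(C)C)[C@@H](O[Si](C)(C)C(C)(C)C)[C@]2(C)CO[Si](C)(C)C(C)(C)C)[C@@H]1C=C
F5 | step 9 | C18 benzyl ether of 16 | O=C1O[C@@H]2CC[C@@H]3[C@@](C)(COCc4ccccc4)C(=O)CC[C@]13[C@@H]2C=C
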